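## Structural features

The target is a linear trimer of 2-aryl-chroman-3-ols (flavan-3-ols), each with a 3,4-dihydroxyphenyl ring B; the upper unit has a 5,7-dihydroxylated ring A, the middle unit a ring A with only the 7-hydroxyl (no oxygen at C5), and the lower unit is (+)-catechin. Two C4→C8 bonds join them (upper C4 to middle C8, middle C4 to lower C8), so upper and middle C4 are diarylmethines and middle and lower C8 each lie between O1 and the 7-oxygen. Upper and middle units each carry three contiguous stereocentres, C2 and C3 both R (2,3-cis) with the C4 aryl trans to the C3 hydroxyl; the lower unit has 2R,3S and a C4 methylene, eight stereocentres in all. The eleven free phenols are sensitive to air and base (C2 can epimerise), and both interflavan bonds can ionise under acid because a C4 cation is stabilised by the ortho and para oxygens of ring A. The real difficulty is twofold: the 2,3-cis-3,4-trans triad must be made twice with absolute control, and the upper interflavan bond ends between the two oxygens of a resorcinol ring, a position that electrophilic substitution avoids in favour of C6. The key step uses the fact that upper C4 is ortho to O1 on ring A (C4–C4a–C8a–O1) and next to the oxygenated C3: C4a, C8a and O1 with C4 as exocyclic carbon form an o-quinone methide, and C3 with its oxygen plus C2 is an α-oxygenated acetaldehyde. The same pattern recurs at middle C4, so the construction can be used a second time.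

## Logic of the disconnections

31 is traced to 30 and then 29 by cutting twelve O–benzyl bonds and two O–Si bonds. The free polyphenol tolerates neither acid, base nor oxidants, so it is released last; every earlier intermediate is then a neutral, lipophilic ether. The forward steps must be a fluoride desilylation and a neutral hydrogenolysis that spare the benzylic O1–C2 and C4–aryl bonds.

29 is opened to 28 at O1–C2 of the middle ring C. An ether bond at a benzylic carbinol can be made with inversion, which converts an acyclic 1,2-anti relationship into 2,3-cis. The demand is a clean SN2 closure at an electron-rich benzylic carbon, with only one free phenol in the molecule.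

28 is cut at the C2–aryl bond into 27 and 12. The carbinol is the adduct of an aryl nucleophile and an α-silyloxy aldehyde, so ring B comes from an arylmagnesium reagent. The demand is attack anti to the silyloxy group.

27 is cut at C3–C4 and at the lactol C–O bond into 24 and 7. This is the key construction used a second time; it removes one ring and two stereocentres. The demand is catalyst control in the presence of two resident flavan units and lactol closure on a single free phenol.

24 is cut at middle C4–lower C8 into 18 and 22 (through 23). The bond is a carbinol–aryl bond, so an aryllithium placed by a bromine atom fixes the regiochemistry between the two oxygens, and the two lower stereocentres arrive intact from 19. The demand is halogen–lithium exchange without proton transfer; the carbinol configuration does not matter because it is erased in the next step.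

22 goes back through 21 and 20 to 19 by cutting the O–benzyl bonds and the C8–Br bond; these are simple functional-group steps on chiral-pool material.

18 goes back through 16 to 14 by cutting the formyl C–C bond and the acetal O–C bond. The formyl carbon, the future middle C4, is placed on the only free ortho position of the only free phenol. This is why the resorcinol ring of 14 carries one benzyl and one methoxymethyl ether: only the oxygen that becomes middle O1 is freed. A symmetrical bis-acetal would require both oxygens to be freed and then told apart on an advanced intermediate. The demand is acetal cleavage that leaves the silyl ether, the benzyl ethers and the C4–aryl bond alone.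

14 is opened to 13 at O1–C2 of the upper ring C, and 13 is cut at C2–aryl into 10 and 12, for the same reasons and with the same demands as in the middle unit.

12 is traced to 11 by cutting the C–Mg bond. Both carbinol constructions need the same ring B nucleophile, so it is made once from the commercial bromide and used twice. The demand is clean magnesium insertion beside two aryl benzyl ethers and a solution that keeps its titre between the two uses.

10 is cut at C3–C4 and at the lactol C–O bond into 6 and 7. This is the key step: one ring, one skeletal bond and two stereocentres from a racemic carbinol. The demand is enamine addition to a methide carbon that carries a doubly ortho-substituted aryl group.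

6 is cut at the carbinol–aryl bond (upper C4–middle C8) into 2 and 4 (through 5). Making the resorcinol carbon between the two oxygens the nucleophile by directed lithiation solves the regiochemical problem of the upper interflavan bond. 2 comes from 1 and 4 from 3 by O-alkylation.

## Other disconnections considered

Alternative 1: The cut removes the whole lower ring A. On heating, the siloxyalkyne dimer A2 (alkyne on middle C4) and the cyclobutenone A3 would combine by 4π opening to a vinylketene, [2+2] addition, a second 4π opening and 6π closure, giving phenol A1 with new bonds C8a–C8, C7–C6 and C8a–C4a. In its favour, the alkyne carbon bound to middle C4 must become lower C8, so the hindered 4→8 regiochemistry is guaranteed; on this point it equals the chosen plan, which fixes it by bromine–lithium exchange. It is better than the chosen plan in one respect: the cascade is thermal and neutral, whereas step 14 needs an acid co-catalyst close to an ionisable C4–aryl bond. Against it, A2 needs a 4-alkynyl group of the right configuration on a 5-deoxyflavan and its conversion into an ynol silyl ether on a large molecule. After A1 the lower ring C with its 2R,3S pair must still be built from the cinnamyl phenol, while the chosen plan takes that unit complete from the chiral pool. It also does nothing for the upper C4–middle C8 bond. On step count it is clearly longer.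

Alternative 2: The cut is O1–C2 of the middle ring C as the last skeletal bond. Fluoride would free the ring A phenoxide of A5, which opens the cis-epoxide at benzylic C2 with inversion to give A4. In its favour, anti opening turns the epoxide geometry directly into 2,3-cis, the 3-hydroxyl emerges unprotected, and the medium is basic. Mechanistically it is the equal of the Mitsunobu closures of steps 7 and 16, both being SN2 reactions with inversion at C2. It is better in needing no phosphonium activation and one desilylation less, although an electron-rich aryl epoxide can ionise just as an activated benzylic alcohol can. Against it, the hard problems move into A5: the Z-alkene, its face-selective epoxidation beside the middle C4 diarylmethine, the configuration of that C4, and the tendency of a 3,4-dialkoxyphenyl epoxide to rearrange. Neither interflavan bond is addressed, so the total step count would be higher than in the chosen plan.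

Alternative 3: The cut is C4–C4a of the upper unit, the other ring bond at the carbon the chosen plan uses. A Lewis acid would induce the symmetric 3,5-bis(benzyloxy)phenyl ether of A7 to open the trans-epoxide at the benzylic carbon in a 6-endo Friedel–Crafts closure, giving A6. In its favour, the two ortho positions of the aryl ether are equivalent, 2,3-cis is already fixed in A7, and the product has the same 4-aryl-flavan-3-ol framework as 14, so on structure it is the equal of the chosen plan. It is better in that the closure is substrate-controlled and has no competing self-condensation of an aldehyde donor. Against it, the attacked carbon bears a 2,6-dioxygenated aryl group, so the opening is cation-like and inversion (3,4-trans) is not assured; the acetal groups also sit next to a Lewis acid. A7 holds three stereocentres that must be set in an acyclic series, probably six or more steps, against three steps to 6 and one catalytic step in the chosen plan.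

Key step: step 4

Remark: the enamine of the (S)-configured catalyst is assumed to add to the E-o-quinone methide with the same topicity as in its additions to E-nitroalkenes, which corresponds to 3R with the C4 aryl trans, as the target requires. The resorcinol oxygens of the key-step precursor are differentiated as one benzyl and one methoxymethyl ether, for the reason given under the disconnections.

Abbreviations used in names: UF = (2R,3R)-5,7-bis(benzyloxy)-2-[3,4-bis(benzyloxy)phenyl]-3-(tert-butyldimethylsilyloxy)chroman-4-yl, with the C2 aryl cis to the C3 oxygen and the C4 bond trans to it (the flavanyl group of 14). LC = (2R,3S)-3,5,7-tris(benzyloxy)-2-[3,4-bis(benzyloxy)phenyl]chroman-8-yl.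

## Steps

Step 1
Reactants: 1 2,4,6-trihydroxybenzaldehyde
Product: 2 2,4-bis(benzyloxy)-6-hydroxybenzaldehyde
Conditions: BnBr (2.1 equiv), K2CO3 (2.2 equiv), DMF, 0 °C → rt
Reagents that add atoms: benzyl bromide, BrCc1ccccc1
Why: Williamson etherification; the para hydroxyl and one ortho hydroxyl are alkylated, and the remaining ortho hydroxyl, hydrogen-bonded to the formyl group, should stay free with two equivalents of bromide.

Step 2
Reactants: 3 3-(benzyloxy)phenol
Product: 4 1-(benzyloxy)-3-(methoxymethoxy)benzene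
Conditions: NaH, MOMCl, DMF, 0 °C → rt
Reagents that add atoms: chloromethyl methyl ether, COCCl
Why: O-alkylation of the sodium phenoxide; gives a resorcinol unit with two different ethers that both direct lithiation to the carbon between them.

Step 3
Reactants: 4 1-(benzyloxy)-3-(methoxymethoxy)benzene; 2 2,4-bis(benzyloxy)-6-hydroxybenzaldehyde
Product: 6 rac-[2,4-bis(benzyloxy)-6-hydroxyphenyl][2-(benzyloxy)-6-(methoxymethoxy)phenyl]methanol, via aryllithium 5 (not isolated)
Conditions: 4 (2.4 equiv), n-BuLi (2.3 equiv), THF, 0 °C; then 2, −78 → 0 °C; H2O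
Reagents that add atoms: none
Why: Directed ortho-metalation at the carbon flanked by both oxygens, then 1,2-addition to the aldehyde; one equivalent of 5 deprotonates the phenol of 2 (returning 4) and the next adds to the formyl group; the carbinol configuration is irrelevant.

Step 4
Reactants: 6 rac-[2,4-bis(benzyloxy)-6-hydroxyphenyl][2-(benzyloxy)-6-(methoxymethoxy)phenyl]methanol; 7 (tert-butyldimethylsilyloxy)acetaldehyde
Product: 10 (3R)-5,7-bis(benzyloxy)-4-[2-(benzyloxy)-6-(methoxymethoxy)phenyl]-3-(tert-butyldimethylsilyloxy)chroman-2-ol (3,4-trans; both C2 anomers), via o-quinone methide 8 (not isolated), via hydroxy aldehyde 9 (not isolated)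
Conditions: 7 (3 equiv), (S)-2-[diphenyl(trimethylsilyloxy)methyl]pyrrolidine (20 mol %), PhCO2H (20 mol %), CH2Cl2, 0 °C → rt
Reagents that add atoms: none
Why: Benzoic acid ionises 6 with loss of water to the o-quinone methide 8, whose methide carbon is the future C4. The amine and 7 form the E-enamine, one face of which is blocked by the diphenyl(silyloxy)methyl group, and its α-carbon adds to the methide carbon, forming C3–C4 and restoring the aromatic ring A. Hydrolysis of the iminium ion by the water released returns the catalyst and gives aldehyde 9, which the ring A phenol traps reversibly as the six-membered lactol 10 (6-exo-trig hemiacetal formation). The closest known reaction type is the secondary-amine-catalysed Michael addition of aldehydes to o-quinone methides formed in situ, which gives trans-3,4-disubstituted chroman-2-ols; here the donor is α-silyloxylated and the methide aryl is doubly ortho-substituted. C3 (R) is set by the shielded enamine face, and C4 by the synclinal approach of the enamine to the E-configured methide, the topicity known from nitroalkene additions. C3 can epimerise through the enamine or the open aldehyde while C4 cannot, so the 3,4-trans lactol is also the thermodynamic product. The step needs lactol closure on the ring A oxygen only, which is secured because this is the only free phenol, the resorcinol oxygens being blocked as benzyl and methoxymethyl ethers. It also needs cross-addition to outrun self-aldol of 7, which the more electrophilic, cation-like methide should ensure.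

Step 5
Reactants: 11 4-bromo-1,2-bis(benzyloxy)benzene
Product: 12 [3,4-bis(benzyloxy)phenyl]magnesium bromide (titrated stock solution in THF)
Conditions: Mg turnings, I2 (cat.), THF, rt → 45 °C; titration, storage under Ar
Reagents that add atoms: magnesium, [Mg]
Why: Grignard formation by insertion of magnesium metal into the aryl C–Br bond; the aryl benzyl ethers are inert, and the solution is made once on a scale that serves steps 6 and 15 and is re-titrated before the second use.

Step 6
Reactants: 10 (3R)-5,7-bis(benzyloxy)-4-[2-(benzyloxy)-6-(methoxymethoxy)phenyl]-3-(tert-butyldimethylsilyloxy)chroman-2-ol; 12 [3,4-bis(benzyloxy)phenyl]magnesium bromide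
Product: 13 (1S,2R,3R)-1-[3,4-bis(benzyloxy)phenyl]-3-[2,4-bis(benzyloxy)-6-hydroxyphenyl]-3-[2-(benzyloxy)-6-(methoxymethoxy)phenyl]-2-(tert-butyldimethylsilyloxy)propan-1-ol
Conditions: 12 (4 equiv, THF solution), THF, −78 → 0 °C; aq NH4Cl
Reagents that add atoms: none
Why: Grignard addition to the open form 9 of the lactol (the first equivalent deprotonates and opens it); polar Felkin–Anh (Cornforth) control places the nucleophile anti to the C–OSi bond and past the hydrogen, giving the 1,2-anti carbinol (1S).

Step 7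
Reactants: 13 (1S,2R,3R)-1-[3,4-bis(benzyloxy)phenyl]-3-[2,4-bis(benzyloxy)-6-hydroxyphenyl]-3-[2-(benzyloxy)-6-(methoxymethoxy)phenyl]-2-(tert-butyldimethylsilyloxy)propan-1-ol
Product: 14 (2R,3R)-5,7-bis(benzyloxy)-2-[3,4-bis(benzyloxy)phenyl]-4-[2-(benzyloxy)-6-(methoxymethoxy)phenyl]-3-(tert-butyldimethylsilyloxy)chroman (2,3-cis; 3,4-trans)
Conditions: PPh3, DIAD, THF, 0 °C → rt
Reagents that add atoms: none
Why: Intramolecular Mitsunobu etherification; the only free phenol displaces the activated benzylic oxygen with inversion (6-exo-tet), so the (1S)-carbinol becomes C2 (R), cis to the C3 silyloxy group.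

Step 8
Reactants: 14 (2R,3R)-5,7-bis(benzyloxy)-2-[3,4-bis(benzyloxy)phenyl]-4-[2-(benzyloxy)-6-(methoxymethoxy)phenyl]-3-(tert-butyldimethylsilyloxy)chroman
Product: 16 (2R,3R)-5,7-bis(benzyloxy)-2-[3,4-bis(benzyloxy)phenyl]-4-[2-(benzyloxy)-6-hydroxyphenyl]-3-(tert-butyldimethylsilyloxy)chroman (2,3-cis; 3,4-trans), via aryl trimethylsilyl ether 15 (not isolated)
Conditions: Me3SiOTf, 2,2′-bipyridyl, CH2Cl2, 0 °C → rt; then H2O, aq NaHCO3
Reagents that add atoms: none
Why: Chemoselective cleavage of an aryl methoxymethyl ether; the silyl triflate–bipyridyl pair turns ArO–CH2OMe into ArO–SiMe3 without free acid, and the labile aryl silyl ether hydrolyses on work-up, leaving benzyl ethers, the alkyl silyl ether and the C4–aryl bond untouched.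

Step 9
Reactants: 16 (2R,3R)-5,7-bis(benzyloxy)-2-[3,4-bis(benzyloxy)phenyl]-4-[2-(benzyloxy)-6-hydroxyphenyl]-3-(tert-butyldimethylsilyloxy)chroman
Product: 18 4-(benzyloxy)-2-hydroxy-3-(UF)benzaldehyde, via hydroxymethyl phenol 17 (not isolated)
Conditions: MgCl2, Et3N, (CH2O)n, THF, reflux; aq NH4Cl
Reagents that add atoms: formaldehyde (as paraformaldehyde), C=O
Why: Magnesium-mediated ortho-formylation (Casnati–Skattebøl); the magnesium phenoxide delivers formaldehyde to its only free ortho position and the benzylic alkoxide is oxidised by a second formaldehyde through hydride transfer, placing the future middle C4 ortho to the future middle O1.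

Step 10
Reactants: 19 (+)-catechin
Product: 20 (2R,3S)-5,7-bis(benzyloxy)-2-[3,4-bis(benzyloxy)phenyl]chroman-3-ol
Conditions: BnBr (4.4 equiv), K2CO3, DMF, 0 °C → rt
Reagents that add atoms: benzyl bromide, BrCc1ccccc1
Why: Williamson benzylation of the four phenols; carbonate does not deprotonate the secondary alcohol, and the mild conditions should avoid epimerisation at C2.

Step 11
Reactants: 20 (2R,3S)-5,7-bis(benzyloxy)-2-[3,4-bis(benzyloxy)phenyl]chroman-3-ol
Product: 21 (2R,3S)-5,7-bis(benzyloxy)-2-[3,4-bis(benzyloxy)phenyl]-8-bromochroman-3-ol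
Conditions: NBS, CH2Cl2, −78 °C → rt
Reagents that add atoms: N-bromosuccinimide, O=C1CCC(=O)N1Br
Why: Electrophilic aromatic bromination; in the tetra-O-benzyl series C8, ortho to O1 and to the 7-oxygen, is the more reactive free ring A position, so one equivalent should give the 8-bromide.

Step 12
Reactants: 21 (2R,3S)-5,7-bis(benzyloxy)-2-[3,4-bis(benzyloxy)phenyl]-8-bromochroman-3-ol
Product: 22 (2R,3S)-3,5,7-tris(benzyloxy)-2-[3,4-bis(benzyloxy)phenyl]-8-bromochroman
Conditions: NaH, BnBr, DMF, 0 °C → rt
Reagents that add atoms: benzyl bromide, BrCc1ccccc1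
Why: Williamson etherification of the secondary alkoxide; the 3-O-benzyl group keeps the alcohol from quenching the aryllithium and leaves in the final hydrogenolysis.

Step 13
Reactants: 22 (2R,3S)-3,5,7-tris(benzyloxy)-2-[3,4-bis(benzyloxy)phenyl]-8-bromochroman; 18 4-(benzyloxy)-2-hydroxy-3-(UF)benzaldehyde
Product: 24 3-(benzyloxy)-2-(UF)-6-[hydroxy(LC)methyl]phenol (both carbinol epimers), via aryllithium 23 (not isolated)
Conditions: 22 (2.5 equiv), n-BuLi (2.4 equiv), THF, −78 °C; then 18, −78 → −30 °C; H2O
Reagents that add atoms: none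
Why: Bromine–lithium exchange, then 1,2-addition of the aryllithium to the salicylaldehyde (one equivalent is spent on the phenol); this joins middle C4 to lower C8 with regiochemistry fixed by the bromine, and the unselective carbinol centre is erased in step 14.

Step 14
Reactants: 24 3-(benzyloxy)-2-(UF)-6-[hydroxy(LC)methyl]phenol; 7 (tert-butyldimethylsilyloxy)acetaldehyde
Product: 27 (3R)-7-(benzyloxy)-8-(UF)-4-(LC)-3-(tert-butyldimethylsilyloxy)chroman-2-ol (3,4-trans; both C2 anomers), via o-quinone methide 25 (not isolated), via hydroxy aldehyde 26 (not isolated)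
Conditions: 7 (4 equiv), (S)-2-[diphenyl(trimethylsilyloxy)methyl]pyrrolidine (30 mol %), PhCO2H (30 mol %), CH2Cl2, 0 °C → rt
Reagents that add atoms: none
Why: The aminocatalytic o-quinone methide Michael addition and lactol closure of step 4 again; the middle ring has no substituent at C5, so methide 25 should be cleanly E, the same catalyst sets C3 (R) with C4 trans, and the single free phenol closes the lactol.

Step 15
Reactants: 27 (3R)-7-(benzyloxy)-8-(UF)-4-(LC)-3-(tert-butyldimethylsilyloxy)chroman-2-ol; 12 [3,4-bis(benzyloxy)phenyl]magnesium bromide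
Product: 28 (1S,2R)-1-[3,4-bis(benzyloxy)phenyl]-3-[4-(benzyloxy)-2-hydroxy-3-(UF)phenyl]-2-(tert-butyldimethylsilyloxy)-3-(LC)propan-1-ol (C3 as C4 of 27)
Conditions: 12 (4 equiv, THF solution), THF, −78 → 0 °C; aq NH4Cl
Reagents that add atoms: none
Why: Grignard addition to the ring-opened aldehyde form of the lactol under polar Felkin–Anh control, as in step 6, giving the 1,2-anti (1S) carbinol.

Step 16
Reactants: 28 (1S,2R)-1-[3,4-bis(benzyloxy)phenyl]-3-[4-(benzyloxy)-2-hydroxy-3-(UF)phenyl]-2-(tert-butyldimethylsilyloxy)-3-(LC)propan-1-ol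
Product: 29 (2R,3R)-7-(benzyloxy)-2-[3,4-bis(benzyloxy)phenyl]-8-(UF)-4-(LC)-3-(tert-butyldimethylsilyloxy)chroman (2,3-cis; 3,4-trans)
Conditions: PPh3, DIAD, THF, 0 °C → rt
Reagents that add atoms: none
Why: Intramolecular Mitsunobu etherification with inversion at the benzylic carbinol, as in step 7; it closes the middle ring C with C2 (R) cis to the C3 silyloxy group and completes the protected trimer.

Step 17
Reactants: 29 (2R,3R)-7-(benzyloxy)-2-[3,4-bis(benzyloxy)phenyl]-8-(UF)-4-(LC)-3-(tert-butyldimethylsilyloxy)chroman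
Product: 30 dodeca-O-benzyl trimer, that is 29 with both silyloxy groups replaced by hydroxyl
Conditions: Bu4NF, THF, rt → 45 °C; H2O
Reagents that add atoms: none
Why: Fluoride cleavage of the two secondary silyl ethers, driven by the Si–F bond; the non-acidic medium is safe for both interflavan bonds.

Step 18
Reactants: 30 dodeca-O-benzyl trimer
Product: 31 the target CNP0270097.1, (2R,3R)-flavan-3,5,7,3′,4′-pentol linked 4→8 (trans to its 3-hydroxyl) to (2R,3R)-flavan-3,7,3′,4′-tetrol linked 4→8 (trans to its 3-hydroxyl) to (+)-catechin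
Conditions: H2 (1 atm), Pd(OH)2/C, THF–MeOH–H2O, rt
Reagents that add atoms: none
Why: Catalytic hydrogenolysis of eleven aryl benzyl ethers and one alkyl benzyl ether under neutral conditions, the standard release of oligomeric flavan-3-ols; no stereocentre is touched.

## Compound list

1 | 2,4,6-trihydroxybenzaldehyde | O=Cc1c(O)cc(O)cc1O | starting material
2 | 2,4-bis(benzyloxy)-6-hydroxybenzaldehyde | O=Cc1c(O)cc(OCc9ccccc9)cc1OCc9ccccc9 | intermediate
3 | 3-(benzyloxy)phenol | Oc1cccc(OCc9ccccc9)c1 | starting material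
4 | 1-(benzyloxy)-3-(methoxymethoxy)benzene | COCOc1cccc(OCc9ccccc9)c1 | intermediate
5 | [2-(benzyloxy)-6-(methoxymethoxy)phenyl]lithium | [Li]c1c(OCOC)cccc1OCc9ccccc9 | intermediate
6 | rac-[2,4-bis(benzyloxy)-6-hydroxyphenyl][2-(benzyloxy)-6-(methoxymethoxy)phenyl]methanol | OC(c1c(O)cc(OCc9ccccc9)cc1OCc9ccccc9)c1c(OCOC)cccc1OCc9ccccc9 | intermediate
7 | (tert-butyldimethylsilyloxy)acetaldehyde | O=CCO[Si](C)(C)C(C)(C)C | starting material
8 | (E)-3,5-bis(benzyloxy)-6-{[2-(benzyloxy)-6-(methoxymethoxy)phenyl]methylidene}cyclohexa-2,4-dien-1-one | O=C1C=C(OCc9ccccc9)C=C(OCc9ccccc9)\C1=C/c1c(OCOC)cccc1OCc9ccccc9 | intermediate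
9 | (2R,3R)-3-[2,4-bis(benzyloxy)-6-hydroxyphenyl]-3-[2-(benzyloxy)-6-(methoxymethoxy)phenyl]-2-(tert-butyldimethylsilyloxy)propanal | O=C[C@H](O[Si](C)(C)C(C)(C)C)[C@H](c1c(O)cc(OCc9ccccc9)cc1OCc9ccccc9)c1c(OCOC)cccc1OCc9ccccc9 | intermediate
10 | (3R)-5,7-bis(benzyloxy)-4-[2-(benzyloxy)-6-(methoxymethoxy)phenyl]-3-(tert-butyldimethylsilyloxy)chroman-2-ol, 3,4-trans, both C2 anomers | c9ccccc9COc1cc(OCc9ccccc9)c2c(c1)OC(O)[C@H](O[Si](C)(C)C(C)(C)C)[C@H]2c1c(OCOC)cccc1OCc9ccccc9 | intermediate
11 | 4-bromo-1,2-bis(benzyloxy)benzene | Brc1ccc(OCc9ccccc9)c(OCc9ccccc9)c1 | starting material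
12 | [3,4-bis(benzyloxy)phenyl]magnesium bromide (titrated THF solution) | Br[Mg]c1ccc(OCc9ccccc9)c(OCc9ccccc9)c1 | intermediate
13 | (1S,2R,3R)-1-[3,4-bis(benzyloxy)phenyl]-3-[2,4-bis(benzyloxy)-6-hydroxyphenyl]-3-[2-(benzyloxy)-6-(methoxymethoxy)phenyl]-2-(tert-butyldimethylsilyloxy)propan-1-ol | O[C@@H](c7ccc(OCc9ccccc9)c(OCc9ccccc9)c7)[C@H](O[Si](C)(C)C(C)(C)C)[C@H](c1c(O)cc(OCc9ccccc9)cc1OCc9ccccc9)c1c(OCOC)cccc1OCc9ccccc9 | intermediate
14 | (2R,3R)-5,7-bis(benzyloxy)-2-[3,4-bis(benzyloxy)phenyl]-4-[2-(benzyloxy)-6-(methoxymethoxy)phenyl]-3-(tert-butyldimethylsilyloxy)chroman, 2,3-cis, 3,4-trans | c9ccccc9COc1cc(OCc9ccccc9)c2c(c1)O[C@H](c7ccc(OCc9ccccc9)c(OCc9ccccc9)c7)[C@H](O[Si](C)(C)C(C)(C)C)[C@H]2c1c(OCc9ccccc9)cccc1OCOC | intermediate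
15 | trimethylsilyl ether of 16 (aryl O–SiMe3 in place of the methoxymethyl ether of 14) | c9ccccc9COc1cc(OCc9ccccc9)c2c(c1)O[C@H](c7ccc(OCc9ccccc9)c(OCc9ccccc9)c7)[C@H](O[Si](C)(C)C(C)(C)C)[C@H]2c1c(OCc9ccccc9)cccc1O[Si](C)(C)C | intermediate
16 | (2R,3R)-5,7-bis(benzyloxy)-2-[3,4-bis(benzyloxy)phenyl]-4-[2-(benzyloxy)-6-hydroxyphenyl]-3-(tert-butyldimethylsilyloxy)chroman, 2,3-cis, 3,4-trans | c9ccccc9COc1cc(OCc9ccccc9)c2c(c1)O[C@H](c7ccc(OCc9ccccc9)c(OCc9ccccc9)c7)[C@H](O[Si](C)(C)C(C)(C)C)[C@H]2c1c(OCc9ccccc9)cccc1O | intermediate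
17 | 3-(benzyloxy)-6-(hydroxymethyl)-2-(UF)phenol | c9ccccc9COc1cc(OCc9ccccc9)c2c(c1)O[C@H](c7ccc(OCc9ccccc9)c(OCc9ccccc9)c7)[C@H](O[Si](C)(C)C(C)(C)C)[C@H]2c1c(OCc9ccccc9)ccc(CO)c1O | intermediate
18 | 4-(benzyloxy)-2-hydroxy-3-(UF)benzaldehyde | c9ccccc9COc1cc(OCc9ccccc9)c2c(c1)O[C@H](c7ccc(OCc9ccccc9)c(OCc9ccccc9)c7)[C@H](O[Si](C)(C)C(C)(C)C)[C@H]2c1c(OCc9ccccc9)ccc(C=O)c1O | intermediate
19 | (+)-catechin | Oc1cc(O)c2c(c1)O[C@H](c1ccc(O)c(O)c1)[C@@H](O)C2 | starting material
20 | (2R,3S)-5,7-bis(benzyloxy)-2-[3,4-bis(benzyloxy)phenyl]chroman-3-ol | c9ccccc9COc1cc(OCc9ccccc9)c2c(c1)O[C@H](c7ccc(OCc9ccccc9)c(OCc9ccccc9)c7)[C@@H](O)C2 | intermediate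
21 | (2R,3S)-5,7-bis(benzyloxy)-2-[3,4-bis(benzyloxy)phenyl]-8-bromochroman-3-ol | c9ccccc9COc1cc(OCc9ccccc9)c2c(c1Br)O[C@H](c7ccc(OCc9ccccc9)c(OCc9ccccc9)c7)[C@@H](O)C2 | intermediate
22 | (2R,3S)-3,5,7-tris(benzyloxy)-2-[3,4-bis(benzyloxy)phenyl]-8-bromochroman | c9ccccc9COc1cc(OCc9ccccc9)c2c(c1Br)O[C@H](c7ccc(OCc9ccccc9)c(OCc9ccccc9)c7)[C@@H](OCc9ccccc9)C2 | intermediate
23 | [(2R,3S)-3,5,7-tris(benzyloxy)-2-[3,4-bis(benzyloxy)phenyl]chroman-8-yl]lithium | c9ccccc9COc1cc(OCc9ccccc9)c2c(c1[Li])O[C@H](c7ccc(OCc9ccccc9)c(OCc9ccccc9)c7)[C@@H](OCc9ccccc9)C2 | intermediate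
24 | 3-(benzyloxy)-2-(UF)-6-[hydroxy(LC)methyl]phenol, both carbinol epimers | c9ccccc9COc1cc(OCc9ccccc9)c2c(c1)O[C@H](c7ccc(OCc9ccccc9)c(OCc9ccccc9)c7)[C@H](O[Si](C)(C)C(C)(C)C)[C@H]2c1c(OCc9ccccc9)ccc(C(O)c3c(OCc9ccccc9)cc(OCc9ccccc9)c4c3O[C@H](c7ccc(OCc9ccccc9)c(OCc9ccccc9)c7)[C@@H](OCc9ccccc9)C4)c1O | intermediate
25 | (E)-3-(benzyloxy)-2-(UF)-6-[(LC)methylidene]cyclohexa-2,4-dien-1-one | c9ccccc9COc1cc(OCc9ccccc9)c2c(c1)O[C@H](c7ccc(OCc9ccccc9)c(OCc9ccccc9)c7)[C@H](O[Si](C)(C)C(C)(C)C)[C@H]2C1=C(OCc9ccccc9)C=C\C(=C/c3c(OCc9ccccc9)cc(OCc9ccccc9)c4c3O[C@H](c7ccc(OCc9ccccc9)c(OCc9ccccc9)c7)[C@@H](OCc9ccccc9)C4)C1=O | intermediate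
26 | (2R)-3-[4-(benzyloxy)-2-hydroxy-3-(UF)phenyl]-2-(tert-butyldimethylsilyloxy)-3-(LC)propanal, C3 as C4 of 27 | c9ccccc9COc1cc(OCc9ccccc9)c2c(c1)O[C@H](c7ccc(OCc9ccccc9)c(OCc9ccccc9)c7)[C@H](O[Si](C)(C)C(C)(C)C)[C@H]2c1c(OCc9ccccc9)ccc([C@@H]([C@@H](O[Si](C)(C)C(C)(C)C)C=O)c3c(OCc9ccccc9)cc(OCc9ccccc9)c4c3O[C@H](c7ccc(OCc9ccccc9)c(OCc9ccccc9)c7)[C@@H](OCc9ccccc9)C4)c1O | intermediate
27 | (3R)-7-(benzyloxy)-8-(UF)-4-(LC)-3-(tert-butyldimethylsilyloxy)chroman-2-ol, 3,4-trans, both C2 anomers | c9ccccc9COc1cc(OCc9ccccc9)c2c(c1)O[C@H](c7ccc(OCc9ccccc9)c(OCc9ccccc9)c7)[C@H](O[Si](C)(C)C(C)(C)C)[C@H]2c1c(OCc9ccccc9)ccc3c1OC(O)[C@H](O[Si](C)(C)C(C)(C)C)[C@H]3c4c(OCc9ccccc9)cc(OCc9ccccc9)c5c4O[C@H](c7ccc(OCc9ccccc9)c(OCc9ccccc9)c7)[C@@H](OCc9ccccc9)C5 | intermediate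
28 | (1S,2R)-1-[3,4-bis(benzyloxy)phenyl]-3-[4-(benzyloxy)-2-hydroxy-3-(UF)phenyl]-2-(tert-butyldimethylsilyloxy)-3-(LC)propan-1-ol, C3 as C4 of 27 | c9ccccc9COc1cc(OCc9ccccc9)c2c(c1)O[C@H](c7ccc(OCc9ccccc9)c(OCc9ccccc9)c7)[C@H](O[Si](C)(C)C(C)(C)C)[C@H]2c1c(OCc9ccccc9)ccc([C@@H]([C@@H](O[Si](C)(C)C(C)(C)C)[C@@H](O)c7ccc(OCc9ccccc9)c(OCc9ccccc9)c7)c3c(OCc9ccccc9)cc(OCc9ccccc9)c4c3O[C@H](c7ccc(OCc9ccccc9)c(OCc9ccccc9)c7)[C@@H](OCc9ccccc9)C4)c1O | intermediate
29 | (2R,3R)-7-(benzyloxy)-2-[3,4-bis(benzyloxy)phenyl]-8-(UF)-4-(LC)-3-(tert-butyldimethylsilyloxy)chroman, 2,3-cis, 3,4-trans (fully protected trimer) | c9ccccc9COc1cc(OCc9ccccc9)c2c(c1)O[C@H](c7ccc(OCc9ccccc9)c(OCc9ccccc9)c7)[C@H](O[Si](C)(C)C(C)(C)C)[C@H]2c1c(OCc9ccccc9)ccc3c1O[C@H](c7ccc(OCc9ccccc9)c(OCc9ccccc9)c7)[C@H](O[Si](C)(C)C(C)(C)C)[C@H]3c4c(OCc9ccccc9)cc(OCc9ccccc9)c5c4O[C@H](c7ccc(OCc9ccccc9)c(OCc9ccccc9)c7)[C@@H](OCc9ccccc9)C5 | intermediate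
30 | dodeca-O-benzyl trimer: 29 with both silyloxy groups replaced by hydroxyl | c9ccccc9COc1cc(OCc9ccccc9)c2c(c1)O[C@H](c7ccc(OCc9ccccc9)c(OCc9ccccc9)c7)[C@H](O)[C@H]2c1c(OCc9ccccc9)ccc3c1O[C@H](c7ccc(OCc9ccccc9)c(OCc9ccccc9)c7)[C@H](O)[C@H]3c4c(OCc9ccccc9)cc(OCc9ccccc9)c5c4O[C@H](c7ccc(OCc9ccccc9)c(OCc9ccccc9)c7)[C@@H](OCc9ccccc9)C5 | intermediate
31 | CNP0270097.1: upper (2R,3R)-5,7,3′,4′-tetrahydroxyflavan-3-ol, 4→8 to middle (2R,3R)-7,3′,4′-trihydroxyflavan-3-ol, 4→8 to (+)-catechin, each C4 bond trans to the 3-hydroxyl of its unit | Oc1cc(O)c2c(c1)O[C@H](c1ccc(O)c(O)c1)[C@H](O)[C@H]2c1c(O)ccc2c1O[C@H](c1ccc(O)c(O)c1)[C@H](O)[C@H]2c1c(O)cc(O)c2c1O[C@H](c1ccc(O)c(O)c1)[C@@H](O)C2 | target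

## Step count and least certain steps

Total: 18 steps. Longest linear sequence: 13 steps (steps 1, 3, 4, 6 to 9 and 13 to 18, from 1). The branch from 3 (step 2) joins at step 3, the branch from 11 (step 5) at steps 6 and 15, and the branch from 19 (steps 10 to 12) at step 13.

Step 4 (key step). The methide carbon of 8 carries an aryl group with two ortho substituents, and the peri benzyloxy group of ring A crowds the E geometry. The likely failures are slow enamine addition, so that self-aldol of 7 and acid-induced decomposition of 6 take over, and erosion of facial selectivity at C4 through a mixed E/Z methide. Fallback: setting out from 6, p-toluenesulfinic acid in CH2Cl2 should give the sulfone 3,5-bis(benzyloxy)-2-{[2-(benzyloxy)-6-(methoxymethoxy)phenyl](4-methylphenylsulfonyl)methyl}phenol F1. With 7, the same amine and aqueous NaHCO3 in CH2Cl2, base-induced 1,4-elimination of sulfinate would release 8 slowly and without acid, so the enamine can be kept in large excess over a low stationary concentration of the methide. The route is rejoined at 10.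

Step 14. The cation derived from 24 is stabilised by two very electron-rich rings and flanked on both sides, so C–C bond formation may be slow or reversible. The two resident flavan units may also oppose the catalyst, and the acid co-catalyst now sits beside an interflavan bond ortho to a free phenol, which invites fragmentation. Fallback: setting out from 24, p-toluenesulfinic acid should give the sulfone 3-(benzyloxy)-2-(UF)-6-[(LC)(4-methylphenylsulfonyl)methyl]phenol F2. Base-triggered release of 25 (aqueous NaHCO3, CH2Cl2) in the presence of 7 and the amine would then avoid acid altogether and return to 27.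

Step 6 (the same applies to step 15). Facial selectivity may be insufficient, because a purely steric arrangement with the large diarylmethyl group anti to the nucleophile, or magnesium chelation by the neighbouring phenoxide, would favour the 1,2-syn carbinol. Fallback: setting out from 13 as a mixture of C1 epimers, MnO2 in CH2Cl2 should oxidise the electron-rich benzylic carbinol to the ketone (2R,3R)-1-[3,4-bis(benzyloxy)phenyl]-3-[2,4-bis(benzyloxy)-6-hydroxyphenyl]-3-[2-(benzyloxy)-6-(methoxymethoxy)phenyl]-2-(tert-butyldimethylsilyloxy)propan-1-one F3. Reduction with BH3·SMe2 and (S)-1-methyl-3,3-diphenyltetrahydro-1H,3H-pyrrolo[1,2-c][1,3,2]oxazaborole (Corey–Bakshi–Shibata reduction), in which the aryl group acts as the large substituent, would return (1S)-13 under reagent control.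

Step 7 (the same applies to step 16). The activated benzylic oxygen next to a 3,4-dialkoxyphenyl group may ionise, which would cause loss of stereospecificity at C2 or elimination.

Step 13. The aryllithium 23 may abstract a benzylic proton from the flanking benzyl ether on warming, and addition to the deprotonated, deactivated salicylaldehyde may be slow, so that protonation of 23 outruns C–C bond formation. Fallback, with reversed polarity: setting out from 22, aryllithium 23 is quenched with DMF to give (2R,3S)-3,5,7-tris(benzyloxy)-2-[3,4-bis(benzyloxy)phenyl]chroman-8-carbaldehyde F4. Setting out from 16, its bromomagnesium phenoxide (EtMgBr, toluene) would be hydroxyalkylated by F4 at the only free ortho position (chelation-controlled ortho-hydroxyalkylation of magnesium phenoxides). This gives 24 directly and makes step 9 unnecessary.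

## Further compounds

F1 | step 4 | 3,5-bis(benzyloxy)-2-{[2-(benzyloxy)-6-(methoxymethoxy)phenyl](4-methylphenylsulfonyl)methyl}phenol (racemic) | Cc1ccc(cc1)S(=O)(=O)C(c1c(O)cc(OCc9ccccc9)cc1OCc9ccccc9)c1c(OCOC)cccc1OCc9ccccc9
F2 | step 14 | 3-(benzyloxy)-2-(UF)-6-[(LC)(4-methylphenylsulfonyl)methyl]phenol (both epimers at the sulfonyl carbon) | c9ccccc9COc1cc(OCc9ccccc9)c2c(c1)O[C@H](c7ccc(OCc9ccccc9)c(OCc9ccccc9)c7)[C@H](O[Si](C)(C)C(C)(C)C)[C@H]2c1c(OCc9ccccc9)ccc(C(c3c(OCc9ccccc9)cc(OCc9ccccc9)c4c3O[C@H](c7ccc(OCc9ccccc9)c(OCc9ccccc9)c7)[C@@H](OCc9ccccc9)C4)S(=O)(=O)c6ccc(C)cc6)c1O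
F3 | step 6 | (2R,3R)-1-[3,4-bis(benzyloxy)phenyl]-3-[2,4-bis(benzyloxy)-6-hydroxyphenyl]-3-[2-(benzyloxy)-6-(methoxymethoxy)phenyl]-2-(tert-butyldimethylsilyloxy)propan-1-one | O=C(c7ccc(OCc9ccccc9)c(OCc9ccccc9)c7)[C@H](O[Si](C)(C)C(C)(C)C)[C@H](c1c(O)cc(OCc9ccccc9)cc1OCc9ccccc9)c1c(OCOC)cccc1OCc9ccccc9
F4 | step 13 | (2R,3S)-3,5,7-tris(benzyloxy)-2-[3,4-bis(benzyloxy)phenyl]chroman-8-carbaldehyde | c9ccccc9COc1cc(OCc9ccccc9)c2c(c1C=O)O[C@H](c7ccc(OCc9ccccc9)c(OCc9ccccc9)c7)[C@@H](OCc9ccccc9)C2
A1 | alternative 1 | benzannulation product: upper–middle dimer bearing the new lower ring A as free phenol, with C7 triisopropylsiloxy, C5 benzyloxy and an E-cinnamyl group at C4a | c9ccccc9COc1cc(OCc9ccccc9)c2c(c1)O[C@H](c7ccc(OCc9ccccc9)c(OCc9ccccc9)c7)[C@H](OCc9ccccc9)[C@H]2c1c(OCc9ccccc9)ccc2c1O[C@H](c7ccc(OCc9ccccc9)c(OCc9ccccc9)c7)[C@H](OCc9ccccc9)[C@H]2c1c(O[Si](C(C)C)(C(C)C)C(C)C)cc(OCc9ccccc9)c(C/C=C/c7ccc(OCc9ccccc9)c(OCc9ccccc9)c7)c1O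
A2 | alternative 1 | upper–middle dimer with a (triisopropylsiloxy)ethynyl group at middle C4, trans to the middle 3-benzyloxy group | c9ccccc9COc1cc(OCc9ccccc9)c2c(c1)O[C@H](c7ccc(OCc9ccccc9)c(OCc9ccccc9)c7)[C@H](OCc9ccccc9)[C@H]2c1c(OCc9ccccc9)ccc2c1O[C@H](c7ccc(OCc9ccccc9)c(OCc9ccccc9)c7)[C@H](OCc9ccccc9)[C@H]2C#CO[Si](C(C)C)(C(C)C)C(C)C
A3 | alternative 1 | 3-(benzyloxy)-4-{(E)-3-[3,4-bis(benzyloxy)phenyl]prop-2-enyl}cyclobut-2-en-1-one (racemic) | O=C1C=C(OCc9ccccc9)C1C/C=C/c7ccc(OCc9ccccc9)c(OCc9ccccc9)c7
A4 | alternative 2 | benzyl-protected trimer with free 3-hydroxyl on the middle unit | c9ccccc9COc1cc(OCc9ccccc9)c2c(c1)O[C@H](c7ccc(OCc9ccccc9)c(OCc9ccccc9)c7)[C@H](OCc9ccccc9)[C@H]2c1c(OCc9ccccc9)ccc2c1O[C@H](c7ccc(OCc9ccccc9)c(OCc9ccccc9)c7)[C@H](O)[C@H]2c1c(OCc9ccccc9)cc(OCc9ccccc9)c2c1O[C@H](c7ccc(OCc9ccccc9)c(OCc9ccccc9)c7)[C@@H](OCc9ccccc9)C2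
A5 | alternative 2 | seco precursor: middle ring A oxygen as tert-butyldimethylsilyl ether, side chain carrying the lower unit at C4 and a cis-epoxide between C3 and the ring B carbon C2 | c9ccccc9COc1cc(OCc9ccccc9)c2c(c1)O[C@H](c7ccc(OCc9ccccc9)c(OCc9ccccc9)c7)[C@H](OCc9ccccc9)[C@H]2c1c(OCc9ccccc9)ccc([C@H](c3c(OCc9ccccc9)cc(OCc9ccccc9)c4c3O[C@H](c7ccc(OCc9ccccc9)c(OCc9ccccc9)c7)[C@@H](OCc9ccccc9)C4)[C@H]5O[C@H]5c7ccc(OCc9ccccc9)c(OCc9ccccc9)c7)c1O[Si](C)(C)C(C)(C)C
A6 | alternative 3 | (2R,3R)-5,7-bis(benzyloxy)-2-[3,4-bis(benzyloxy)phenyl]-4-[2,6-bis(methoxymethoxy)phenyl]chroman-3-ol, 2,3-cis, 3,4-trans | c9ccccc9COc1cc(OCc9ccccc9)c2c(c1)O[C@H](c7ccc(OCc9ccccc9)c(OCc9ccccc9)c7)[C@H](O)[C@H]2c1c(OCOC)cccc1OCOC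
A7 | alternative 3 | 3,5-bis(benzyloxy)phenyl ether of trans-2,3-epoxy-1-[3,4-bis(benzyloxy)phenyl]-3-[2,6-bis(methoxymethoxy)phenyl]propan-1-ol | c9ccccc9COc1cc(OCc9ccccc9)cc(c1)O[C@H](c7ccc(OCc9ccccc9)c(OCc9ccccc9)c7)[C@@H]2O[C@H]2c1c(OCOC)cccc1OCOC
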